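The route rests on cutting the bond between C6 of the benzo ring of the 1,4-benzodioxane and the neighbouring stilbene CH. The key step exploits that C6 stands para to ring oxygen O1: para-bromination of a 2-alkoxyphenol places the coupling handle and fixes the dioxane regiochemistry in one move. In the last step a Mizoroki–Heck reaction without protecting groups joins the enantiopure (2R,3R)-6-bromobenzodioxane, carrying three free OH groups, to 5-vinylresorcinol; it forms the aryl–alkenyl bond, sets the E-alkene and releases the target directly. The bromide arises from an Evans syn-aldol reaction (C2) and a biomimetic quinone methide ring closure (C3, trans).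

Key step: step 9

Remark: the target is read as the trans-(2R,3R) isomer. In benzodioxine numbering, C2 carries CH2OH and is bound to O1, C3 carries the syringyl ring and is bound to O4, and C6 carries the styryl group. Compound 3 is taken as a catalogue compound.

Step 1
Reactants: 1 2-(allyloxy)phenol
Product: 2 2-(allyloxy)-4-bromophenol
Conditions: NBS (1.0 equiv), MeCN, −10 to 0 °C, dark
Reagents that add atoms: N-bromosuccinimide, O=C1CCC(=O)N1Br
Why: Electrophilic aromatic bromination with NBS in MeCN is directed by the free OH, the strongest donor, to its open para position, and the activated ring reacts far faster than the allyl C=C.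

Step 2
Reactants: 2 2-(allyloxy)-4-bromophenol; 3 (S)-4-benzyl-3-(chloroacetyl)oxazolidin-2-one
Product: 4 (S)-3-{[2-(allyloxy)-4-bromophenoxy]acetyl}-4-benzyloxazolidin-2-one
Conditions: K2CO3 (1.5 equiv), NaI (0.1 equiv), acetone, rt to 40 °C
Reagents that add atoms: none
Why: Williamson-type SN2 displacement in which the phenoxide of 2 attacks the strongly activated alpha-chloro imide carbon under iodide catalysis, an irreversible event that outruns reversible attack at the imide carbonyl and leaves the auxiliary stereocentre untouched.

Step 3
Reactants: 5 syringaldehyde (4-hydroxy-3,5-dimethoxybenzaldehyde)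
Product: 6 4-(allyloxy)-3,5-dimethoxybenzaldehyde
Conditions: allyl bromide (1.2 equiv), K2CO3 (1.5 equiv), DMF, 50 °C
Reagents that add atoms: allyl bromide, C=CCBr
Why: Williamson ether synthesis on the acidic syringyl OH with a reactive allylic halide masks the phenol for the boron aldol step with the same group that 2 carries, so that one later operation removes both.

Step 4
Reactants: 4 (S)-3-{[2-(allyloxy)-4-bromophenoxy]acetyl}-4-benzyloxazolidin-2-one; 6 4-(allyloxy)-3,5-dimethoxybenzaldehyde
Product: 8 (4S)-3-{(2S,3R)-2-[2-(allyloxy)-4-bromophenoxy]-3-[4-(allyloxy)-3,5-dimethoxyphenyl]-3-hydroxypropanoyl}-4-benzyloxazolidin-2-one, via Z-dibutylboron enolate 7 (not isolated)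
Conditions: Bu2BOTf (1.2 equiv), Et3N (1.4 equiv), CH2Cl2, −78 to 0 °C; 6, −78 to 0 °C; then pH 7 buffer, MeOH, 30% H2O2, 0 °C
Reagents that add atoms: none
Why: Evans syn-aldol reaction in which soft enolisation gives the Z-boron enolate 7, which reacts through a Zimmerman–Traxler chair on the face away from the benzyl group of the (S)-auxiliary and so sets C2 of the acyl chain as S (the later C2 of the dioxane ring) and C3 as R.

Step 5
Reactants: 8 syn-aldol adduct
Product: 9 (1R,2R)-2-[2-(allyloxy)-4-bromophenoxy]-1-[4-(allyloxy)-3,5-dimethoxyphenyl]propane-1,3-diol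
Conditions: LiBH4 (2.5 equiv), MeOH (2.5 equiv), THF, 0 °C
Reagents that add atoms: none
Why: Reductive cleavage of the N-acyl oxazolidinone with LiBH4 attacks the more electrophilic exocyclic carbonyl and gives the primary alcohol without touching the aryl bromide, the allyl ethers or either stereocentre, the descriptor of the aryloxy carbon changing from S to R only because the priorities change.

Step 6
Reactants: 9 bis-allyl diol
Product: 10 (1R,2R)-2-(4-bromo-2-hydroxyphenoxy)-1-(4-hydroxy-3,5-dimethoxyphenyl)propane-1,3-diol
Conditions: Pd(PPh3)4 (5 mol %), morpholine (6 equiv), THF, rt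
Reagents that add atoms: none
Why: Tsuji–Trost deallylation in which zerovalent palladium ionises both aryl allyl ethers at room temperature to pi-allyl complexes that morpholine captures, while the electron-rich C–Br bond does not undergo oxidative addition under these conditions.

Step 7
Reactants: 10 (1R,2R)-2-(4-bromo-2-hydroxyphenoxy)-1-(4-hydroxy-3,5-dimethoxyphenyl)propane-1,3-diol
Product: 12 [(2R,3R)-6-bromo-3-(4-hydroxy-3,5-dimethoxyphenyl)-2,3-dihydro-1,4-benzodioxin-2-yl]methanol, via quinone methide 11 (not isolated)
Conditions: TsOH·H2O (0.1 equiv), CH2Cl2/THF 5:1, 0.01 M, rt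
Reagents that add atoms: none
Why: Acid-catalysed dehydration of the p-hydroxybenzyl alcohol gives quinone methide 11 (reacting as its O-protonated form), which the neighbouring catechol OH captures by 6-exo-trig oxa-1,6-addition as in the presumed biosynthesis; the fixed C2 centre steers the aryl and CH2OH groups into the diequatorial trans arrangement, and the reversibility of the closure funnels material to the (2R,3R) isomer.

Step 8
Reactants: 13 3,5-dihydroxybenzaldehyde
Product: 14 5-vinylbenzene-1,3-diol (5-vinylresorcinol)
Conditions: MePPh3Br (3.5 equiv), KOtBu (3.4 equiv), THF, 0 °C to rt; aq NH4Cl; used fresh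
Reagents that add atoms: methyltriphenylphosphonium bromide, C[P+](c1ccccc1)(c1ccccc1)c1ccccc1.[Br-]
Why: Wittig methylenation with excess ylide, in which the first two equivalents of base only deprotonate the meta phenols, whose oxido groups are not conjugated with the aldehyde, so the carbonyl stays reactive and no protecting group is needed.

Step 9
Reactants: 12 [(2R,3R)-6-bromo-3-(4-hydroxy-3,5-dimethoxyphenyl)-2,3-dihydro-1,4-benzodioxin-2-yl]methanol; 14 5-vinylbenzene-1,3-diol
Product: 15 5-[(E)-2-[(2R,3R)-3-(4-hydroxy-3,5-dimethoxyphenyl)-2-(hydroxymethyl)-2,3-dihydro-1,4-benzodioxin-6-yl]ethenyl]benzene-1,3-diol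
Conditions: Pd(OAc)2 (5 mol %), P(o-tol)3 (15 mol %), Et3N (4 equiv), BHT (1 mol %), DMF, 100 °C, Ar
Reagents that add atoms: none
Why: Mizoroki–Heck reaction: zerovalent palladium, formed in situ from Pd(OAc)2 and the phosphine, inserts into the C6–Br bond of 12, the aryl–palladium bromide adds syn across the vinyl group of 14 with the aryl group going to the terminal CH2 carbon, and bond rotation, syn beta-hydride elimination and capture of HBr by Et3N release the stilbene and regenerate the catalyst. The closest known reaction type is the tri-o-tolylphosphine-assisted Heck arylation of styrenes with bromophenols and bromoanisoles, which proceeds with free OH groups because amine bases leave most of the phenol protonated. No ring is closed and no stereocentre is created; the one new stereoelement, the E double bond, is controlled by the elimination conformer that keeps the two aryl groups anti. The step needs regioselectivity for the linear 1,2-diaryl alkene, secured by the steric and electronic bias of the neutral aryl–palladium bromide for the unsubstituted terminus of a styrene, and site selectivity, secured by the single carbon–halogen bond in 12. The stereocentres C2 and C3 are spectators: C2 has no acidic or ionisable bond, and any reversible opening at C3 through the quinone methide recloses under the control of C2 to the trans isomer.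

Compound list
1 | 2-(allyloxy)phenol | C=CCOc1ccccc1O | starting material
2 | 2-(allyloxy)-4-bromophenol | C=CCOc1cc(Br)ccc1O | intermediate
3 | (S)-4-benzyl-3-(chloroacetyl)oxazolidin-2-one | O=C(CCl)N1C(=O)OC[C@@H]1Cc1ccccc1 | starting material
4 | (S)-3-{[2-(allyloxy)-4-bromophenoxy]acetyl}-4-benzyloxazolidin-2-one | C=CCOc1cc(Br)ccc1OCC(=O)N1C(=O)OC[C@@H]1Cc1ccccc1 | intermediate
5 | syringaldehyde | COc1cc(C=O)cc(OC)c1O | starting material
6 | 4-(allyloxy)-3,5-dimethoxybenzaldehyde | C=CCOc1c(OC)cc(C=O)cc1OC | intermediate
7 | (Z)-dibutylboron enolate of 4 (aryloxy and boryloxy groups on the same side) | C=CCOc1cc(Br)ccc1O/C=C(\OB(CCCC)CCCC)N1C(=O)OC[C@@H]1Cc1ccccc1 | intermediate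
8 | (4S)-3-{(2S,3R)-2-[2-(allyloxy)-4-bromophenoxy]-3-[4-(allyloxy)-3,5-dimethoxyphenyl]-3-hydroxypropanoyl}-4-benzyloxazolidin-2-one | C=CCOc1c(OC)cc(cc1OC)[C@@H](O)[C@@H](C(=O)N1C(=O)OC[C@@H]1Cc1ccccc1)Oc1ccc(Br)cc1OCC=C | intermediate
9 | (1R,2R)-2-[2-(allyloxy)-4-bromophenoxy]-1-[4-(allyloxy)-3,5-dimethoxyphenyl]propane-1,3-diol | C=CCOc1c(OC)cc(cc1OC)[C@@H](O)[C@@H](CO)Oc1ccc(Br)cc1OCC=C | intermediate
10 | (1R,2R)-2-(4-bromo-2-hydroxyphenoxy)-1-(4-hydroxy-3,5-dimethoxyphenyl)propane-1,3-diol | COc1cc(cc(OC)c1O)[C@@H](O)[C@@H](CO)Oc1ccc(Br)cc1O | intermediate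
11 | 4-[(2S)-2-(4-bromo-2-hydroxyphenoxy)-3-hydroxypropylidene]-2,6-dimethoxycyclohexa-2,5-dien-1-one (p-quinone methide, reacting as its O-protonated form) | COC1=CC(=C[C@@H](CO)Oc2ccc(Br)cc2O)C=C(OC)C1=O | intermediate
12 | [(2R,3R)-6-bromo-3-(4-hydroxy-3,5-dimethoxyphenyl)-2,3-dihydro-1,4-benzodioxin-2-yl]methanol (trans) | COc1cc([C@H]2Oc3cc(Br)ccc3O[C@@H]2CO)cc(OC)c1O | intermediate
13 | 3,5-dihydroxybenzaldehyde | O=Cc1cc(O)cc(O)c1 | starting material
14 | 5-vinylbenzene-1,3-diol | C=Cc1cc(O)cc(O)c1 | intermediate
15 | 5-[(E)-2-[(2R,3R)-3-(4-hydroxy-3,5-dimethoxyphenyl)-2-(hydroxymethyl)-2,3-dihydro-1,4-benzodioxin-6-yl]ethenyl]benzene-1,3-diol | COc1cc([C@H]2Oc3cc(/C=C/c4cc(O)cc(O)c4)ccc3O[C@@H]2CO)cc(OC)c1O | target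

Total step count: 9. Longest linear sequence: 7 steps (1, 2, 4, 5, 6, 7, 9).

Steps most likely to fail

Step 9.
- **What may go wrong:** oxidative addition into the electron-rich C6–Br bond may be sluggish at a temperature at which the vinylresorcinol polymerises. The free phenols may also deactivate the catalyst.
- **Fallback:** it sets out from 14 and 12 and comes back at 15. Cross-metathesis of 14 with vinylboronic acid pinacol ester (second-generation Grubbs catalyst, CH2Cl2, 40 °C) should give (E)-5-[2-(4,4,5,5-tetramethyl-1,3,2-dioxaborolan-2-yl)ethenyl]benzene-1,3-diol F1, in which the E geometry is already fixed. Suzuki–Miyaura coupling of F1 with 12 (PdCl2(dppf), K3PO4, dioxane/H2O, 70 °C) then forms the same C6–CH bond. It does so by transmetallation and reductive elimination instead of carbopalladation, at lower temperature and with retention of the alkene geometry, and gives 15.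

Step 7.
- **What may go wrong:** trans selectivity in the ring closure may be incomplete. Acid may cleave the beta-aryl ether, the benzylic cation may be trapped intermolecularly, and proton loss next to the cation would erode C2.
- **Fallback:** it sets out from 10 and comes back at 12. Peracetylation of 10 (Ac2O, pyridine, DMAP, rt) should give (1R,2R)-1-(4-acetoxy-3,5-dimethoxyphenyl)-2-(2-acetoxy-4-bromophenoxy)propane-1,3-diyl diacetate F2. Treatment of F2 with K2CO3 in THF/MeOH at 0 °C to rt cleaves the aryl acetates first. The syringyl phenoxide then expels the benzylic acetate by 1,6-elimination, so 11 is generated under basic instead of acidic conditions. The adjacent catechol phenoxide adds to 11 faster than the solvent does, and methanolysis of the primary acetate completes the conversion to 12.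

Step 2.
- **What may go wrong:** acyl transfer from the imide to the phenoxide, with loss of the auxiliary, may compete with substitution at the CH2Cl carbon.
- **Fallback:** it sets out from 2 and comes back at 4, and builds the imide by N-acylation instead of O-alkylation. Compound 2 is alkylated with sodium chloroacetate (NaOH, H2O, reflux) to [2-(allyloxy)-4-bromophenoxy]acetic acid F3. F3 is activated with PivCl and Et3N (THF, −20 °C) as [2-(allyloxy)-4-bromophenoxy]acetic pivalic anhydride F4. F4 acylates (S)-4-benzyloxazolidin-2-one (LiCl, Et3N, THF, rt) to give 4.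

Further compounds
F1 | step 9 | (E)-5-[2-(4,4,5,5-tetramethyl-1,3,2-dioxaborolan-2-yl)ethenyl]benzene-1,3-diol | CC1(C)OB(/C=C/c2cc(O)cc(O)c2)OC1(C)C
F2 | step 7 | (1R,2R)-1-(4-acetoxy-3,5-dimethoxyphenyl)-2-(2-acetoxy-4-bromophenoxy)propane-1,3-diyl diacetate | COc1cc(cc(OC)c1OC(C)=O)[C@@H](OC(C)=O)[C@@H](COC(C)=O)Oc1ccc(Br)cc1OC(C)=O
F3 | step 2 | [2-(allyloxy)-4-bromophenoxy]acetic acid | C=CCOc1cc(Br)ccc1OCC(=O)O
F4 | step 2 | [2-(allyloxy)-4-bromophenoxy]acetic pivalic anhydride | C=CCOc1cc(Br)ccc1OCC(=O)OC(=O)C(C)(C)C
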